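**Plan**

- Atom labels follow the quinoline numbering of the target (N1, C2–C4, C4a, C5–C8, C8a; side chain C1'–C5'). Retrosynthesis: remove the N-oxide oxygen, then cut in one operation the C4a–C5 ring bond and the C1'–C2' bond of the side chain. The remaining pyridine is cut at C8a–C8, C4–OMe and C4a–Br, back to a commercial 4-pyridone.
- Forward: the pyridine ring is bought complete with its methyl and C3 methoxy groups. C4a is brominated, the C4 carbonyl becomes chloride, a pent-4-enyl chain is put on C8a by radical alkylation, and chloride is exchanged for methoxide.
- The carbocycle is then closed by a nickel-catalysed reductive aryl–alkylation. C4a adds to the inner alkene carbon (6-exo) and the outer alkene carbon is coupled with (4-bromobutyl)benzene in the same operation. N-oxidation ends the route.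
- Enabling feature: C5, the sp3 ring carbon bonded to the pyridine β-carbon C4a, is a CH carrying an exocyclic CH2. C5 and C1' are therefore the two carbons of a terminal vinyl group held on C8a by the C8–C7–C6 chain. The nitrogen, flanked by the C2 methyl and C8, is too hindered to bind nickel.
- Stereochemistry: the single stereocentre (C5, R) is set in the ring closure by a chiral bioxazoline ligand on nickel and is not touched afterwards.

Key step: step 5

Assumption: the sense of induction of the bioxazoline ligand in step 5 cannot be predicted with certainty; the (S,S) ligand is written, and its mirror image is used if that is the one that delivers (5R).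

**Route**

Step 1
Reactants: 1 3-methoxy-2-methylpyridin-4(1H)-one
Product: 2 5-bromo-3-methoxy-2-methylpyridin-4(1H)-one
Conditions: NBS (1.05 equiv), DMF, 0 °C to rt
Reagents that add atoms: N-bromosuccinimide, O=C1CCC(=O)N1Br
Why: Electrophilic bromination of the 4-pyridone (a vinylogous amide) should occur at its only free β-carbon, C5, since C3 is blocked by the methoxy group.

Step 2
Reactants: 2 5-bromo-3-methoxy-2-methylpyridin-4(1H)-one
Product: 3 5-bromo-4-chloro-3-methoxy-2-methylpyridine
Conditions: POCl3 (neat), 100 °C; then ice, aq. NaHCO3
Reagents that add atoms: phosphoryl chloride, O=P(Cl)(Cl)Cl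
Why: Deoxychlorination of a 4-pyridone with POCl3 is the standard route to 4-chloropyridines and should leave the bromide and the methoxy group untouched.

Step 3
Reactants: 3 5-bromo-4-chloro-3-methoxy-2-methylpyridine; 4 hex-5-enoic acid
Product: 5 3-bromo-4-chloro-5-methoxy-6-methyl-2-(pent-4-en-1-yl)pyridine
Conditions: AgNO3 (20 mol %), (NH4)2S2O8 (2 equiv), CF3CO2H (1.5 equiv), MeCN/H2O 1:1, 60 °C
Reagents that add atoms: none
Why: Minisci reaction: silver-catalysed persulfate decarboxylation of 4 gives a nucleophilic pent-4-enyl radical, whose tether is too short to cyclise, and it should add to the protonated pyridine at the only unsubstituted α-position before oxidative rearomatisation.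

Step 4
Reactants: 5 3-bromo-4-chloro-5-methoxy-6-methyl-2-(pent-4-en-1-yl)pyridine
Product: 6 3-bromo-4,5-dimethoxy-6-methyl-2-(pent-4-en-1-yl)pyridine
Conditions: NaOMe (3 equiv), MeOH/DMF, 80 °C
Reagents that add atoms: sodium methoxide, C[O-].[Na+]
Why: Nucleophilic aromatic substitution (addition–elimination) by methoxide should occur at the 4-chloride, the only halogen conjugated to the ring nitrogen, while the β-bromide is not activated and the alkene is inert.

Step 5
Reactants: 6 3-bromo-4,5-dimethoxy-6-methyl-2-(pent-4-en-1-yl)pyridine; 7 (4-bromobutyl)benzene
Product: 8 (5R)-3,4-dimethoxy-2-methyl-5-(5-phenylpentyl)-5,6,7,8-tetrahydroquinoline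
Conditions: 7 (2 equiv), NiBr2·dme (10 mol %; dme = MeOCH2CH2OMe), (S,S)-iPr-BiOX [(4S,4'S)-4,4'-diisopropyl-4,4',5,5'-tetrahydro-2,2'-bioxazole] (15 mol %), Mn powder (3 equiv), NaI (0.5 equiv), DMA, 20 °C
Reagents that add atoms: none
Why: Proposed new method: oxidative addition of the C3–Br bond of 6 to zerovalent nickel bearing the chiral bioxazoline gives an aryl–nickel bond at the future C4a, which adds across the tethered terminal alkene by migratory insertion to form the C4a–C5 bond and a primary CH2–Ni bond; this alkylnickel abstracts bromine from 7, recombines with the 4-phenylbutyl radical, and reductive elimination from trivalent nickel forms the side-chain C–C bond while Mn returns nickel to its low-valent state. The closest known reaction type is the nickel-catalysed enantioselective reductive aryl–alkylation of aryl bromides carrying tethered 1,1-disubstituted unactivated alkenes with primary alkyl bromides, which gives benzo-fused rings with quaternary centres; the extension here is to a monosubstituted alkene (tertiary centre), a six-membered ring and a 3-bromopyridine. The one ring closed, the carbocycle, forms by 6-exo-trig carbometalation, favoured over 7-endo because nickel ends on the unhindered primary carbon. The new stereocentre C5 is fixed in the insertion step, where the C2-symmetric ligand differentiates the two faces of the alkene as the tether folds into a chair-like array on the square-planar aryl–nickel unit. The step needs cyclisation before any direct aryl–alkyl coupling and alkyl capture before β-hydride loss from C5–H: the two ortho substituents of the C–Br carbon (the C4 methoxy group and the C2 chain) retard bimolecular coupling at the aryl–nickel stage while insertion is intramolecular, bidentate N,N ligands on nickel are slow in β-hydride elimination, an excess of 7 with NaI keeps radical capture fast, and the ring nitrogen, flanked by the C6 methyl group and the chain, is too hindered to bind the catalyst.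

Step 6
Reactants: 8 (5R)-3,4-dimethoxy-2-methyl-5-(5-phenylpentyl)-5,6,7,8-tetrahydroquinoline
Product: 9 (5R)-3,4-dimethoxy-2-methyl-5-(5-phenylpentyl)-5,6,7,8-tetrahydroquinoline 1-oxide
Conditions: mCPBA (1.2 equiv), CH2Cl2, 0 °C to rt; aq. Na2S2O3/NaHCO3 wash
Reagents that add atoms: 3-chloroperbenzoic acid, OOC(=O)c1cccc(Cl)c1
Why: Peracid N-oxidation of an electron-rich 2,6-dialkylpyridine should be clean because no alkene, amine or sulfide remains to compete, and the C5 stereocentre is not involved.

**Compound list**

1 | 3-methoxy-2-methylpyridin-4(1H)-one | COc1c(C)[nH]ccc1=O | starting material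
2 | 5-bromo-3-methoxy-2-methylpyridin-4(1H)-one | COc1c(C)[nH]cc(Br)c1=O | intermediate
3 | 5-bromo-4-chloro-3-methoxy-2-methylpyridine | COc1c(C)ncc(Br)c1Cl | intermediate
4 | hex-5-enoic acid | C=CCCCC(=O)O | starting material
5 | 3-bromo-4-chloro-5-methoxy-6-methyl-2-(pent-4-en-1-yl)pyridine | COc1c(C)nc(CCCC=C)c(Br)c1Cl | intermediate
6 | 3-bromo-4,5-dimethoxy-6-methyl-2-(pent-4-en-1-yl)pyridine | COc1c(OC)c(C)nc(CCCC=C)c1Br | intermediate
7 | (4-bromobutyl)benzene | BrCCCCc1ccccc1 | starting material
8 | (5R)-3,4-dimethoxy-2-methyl-5-(5-phenylpentyl)-5,6,7,8-tetrahydroquinoline | COc1c(OC)c(C)nc2c1[C@H](CCCCCc1ccccc1)CCC2 | intermediate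
9 | (5R)-3,4-dimethoxy-2-methyl-5-(5-phenylpentyl)-5,6,7,8-tetrahydroquinoline 1-oxide | COc1c(OC)c(C)[n+]([O-])c2c1[C@H](CCCCCc1ccccc1)CCC2 | target

**Step count and risks**

Total steps: 6. Longest linear sequence: 6.

Steps most likely to fail:

1. Step 5. The cyclised alkylnickel may lose a β-hydride from C5–H before it captures the alkyl partner, the aryl–nickel species may couple directly with 7 without cyclising, or the monosubstituted alkene may insert with poor facial selectivity. The fallback sets out from 6 and returns at 8, closing the same bond by a known allylsilane-terminated asymmetric Heck reaction. Cross-metathesis of 6 with allyltrimethylsilane (second-generation Hoveyda–Grubbs catalyst, CH2Cl2, 40 °C) should give 3-bromo-4,5-dimethoxy-6-methyl-2-[(4E)-6-(trimethylsilyl)hex-4-en-1-yl]pyridine F1. Intramolecular Heck cyclisation (Pd2(dba)3, (R)- or (S)-BINAP as required, Ag3PO4, DMF, 80 °C) should then close the ring 6-exo and expel the silyl group to give (5S)-5-ethenyl-3,4-dimethoxy-2-methyl-5,6,7,8-tetrahydroquinoline F2. Cross-metathesis of F2 with 5-phenylpent-1-ene should give (5S)-3,4-dimethoxy-2-methyl-5-[(1E)-5-phenylpent-1-en-1-yl]-5,6,7,8-tetrahydroquinoline F3. Diimide reduction (TsNHNH2, NaOAc, THF/H2O, reflux), chosen to avoid alkene migration through the allylic stereocentre, should give 8.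

2. Step 3. Conversion of the pyridinium may be low, and the oxidising radical medium may engage the terminal alkene (radical addition, oligomerisation). The fallback sets out from 3 and returns at 6, replacing the radical alkylation by a polar one and bypassing step 4 as well. Oxidation of 3 with mCPBA should give 5-bromo-4-chloro-3-methoxy-2-methylpyridine 1-oxide F4. NaOMe in MeOH should displace the 4-chloride, which is far more reactive at the N-oxide level, to give 5-bromo-3,4-dimethoxy-2-methylpyridine 1-oxide F5. Addition of commercial pent-4-en-1-ylmagnesium bromide to the free α-carbon (THF, −40 °C), followed by Ac2O at 120 °C, which removes the N-oxygen as acetate and rearomatises, should give 6.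

3. Step 4. Displacement at C4 may be sluggish because the carbon is flanked by two ortho substituents and the pyridine is not N-activated, and methoxide may instead demethylate the neighbouring methyl ether. The fallback sets out from 2 and returns at 6, so that no chloride has to be displaced. O-Methylation of the pyridone oxygen of 2 (MeI, Ag2CO3, toluene, 60 °C, dark) should give 5-bromo-3,4-dimethoxy-2-methylpyridine F6. F6 is then alkylated at its free α-position with 4 under the Minisci conditions of step 3 to give 6.

**Further compounds**

F1 | step 5 | 3-bromo-4,5-dimethoxy-6-methyl-2-[(4E)-6-(trimethylsilyl)hex-4-en-1-yl]pyridine | COc1c(OC)c(C)nc(CCC/C=C/C[Si](C)(C)C)c1Br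
F2 | step 5 | (5S)-5-ethenyl-3,4-dimethoxy-2-methyl-5,6,7,8-tetrahydroquinoline | COc1c(OC)c(C)nc2c1[C@H](C=C)CCC2
F3 | step 5 | (5S)-3,4-dimethoxy-2-methyl-5-[(1E)-5-phenylpent-1-en-1-yl]-5,6,7,8-tetrahydroquinoline | COc1c(OC)c(C)nc2c1[C@H](/C=C/CCCc1ccccc1)CCC2
F4 | step 3 | 5-bromo-4-chloro-3-methoxy-2-methylpyridine 1-oxide | COc1c(C)[n+]([O-])cc(Br)c1Cl
F5 | step 3 | 5-bromo-3,4-dimethoxy-2-methylpyridine 1-oxide | COc1c(OC)c(Br)c[n+]([O-])c1C
F6 | step 4 | 5-bromo-3,4-dimethoxy-2-methylpyridine | COc1c(OC)c(Br)cnc1C
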